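**Assumption:** all bicyclic compounds are numbered like the target (C1–C3, C3a, C4–C8, C8a). The given SMILES is read as (3R,3aS,4R,8aR): the C3 hydroxyl, the C4 acyloxy group and the C8a methyl lie on one face, H3a and H4 on the other.

## Retrosynthetic overview

1. Ester C(=O)–O last: target 16 ⇒ cis-1,3-diol 13 + 4-(acetyloxy)benzoyl chloride 14.
2. Key disconnection, the C4–O bond: 13 ⇒ epoxy alcohol 12 ⇒ allylic alcohol 11. The C3 hydroxyl delivers oxygen to C4 on its own face (sets C4), and opening of the C3a–O bond then places H3a trans to it (sets C3a).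
3. 11 ⇒ enone 10 + isopropyl nucleophile, added anti to the angular methyl (sets C3).
4. 10 ⇒ 7 by ring-closing metathesis and dehydration; 7 ⇒ 3-methylcyclopent-2-en-1-one + allylsilane + 3-methylbut-3-enal by a new enantioselective conjugate allylation/aldol (sets C8a).
5. Ring order: ring A (five-membered) is bought; ring B (seven-membered) is closed second by metathesis.

## Route

**Step 1**
Reactants: 1 3-methylbut-3-en-1-ol
Product: 2 3-methylbut-3-enal
Conditions: Dess–Martin periodinane (1.1 equiv), CH2Cl2, 0 °C → rt; cold aq NaHCO3 wash, dry, short-path distillation into toluene; used the same day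
Reagents that add atoms: none
Why: Dess–Martin oxidation stops at the aldehyde under near-neutral conditions, which keeps the β,γ-double bond from moving into conjugation.

**Step 2**
Reactants: 3 3-methylcyclopent-2-en-1-one; 4 trimethyl(prop-2-en-1-yl)silane; 2 3-methylbut-3-enal
Product: 7 (3R)-2-(1-hydroxy-3-methylbut-3-en-1-yl)-3-methyl-3-(prop-2-en-1-yl)cyclopentan-1-one, via silyl enol ether 5 (not isolated), via silylated aldol 6 (not isolated)
Conditions: confined chiral imidodiphosphorimidate Brønsted acid (IDPi, 3,3′-diaryl-BINOL-derived, N-triflyl; 2 mol%), 4 (1.2 equiv), toluene, −60 °C; excess 4 removed in vacuo; then 2, −78 → −40 °C; then 1 M HCl/THF, 0 °C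
Reagents that add atoms: none
Why: Proposed new method: the acid is silylated by 4 to a silylium/IDPi ion pair that activates 3 at oxygen inside the chiral anion, so the allylsilane attacks one face of the β-carbon (Hosomi–Sakurai conjugate allylation) and sets C8a as R. Silicon passes to oxygen to give the regiodefined enol silane 5 and regenerate the silylium, which then catalyses the Mukaiyama aldol of 5 with 2 at the carbon next to the quaternary centre. The closest known chemistry is the racemic TiCl4- or HNTf2-promoted conjugate Sakurai allylation/aldol of β-substituted cyclic enones, together with IDPi-silylium-catalysed enantioselective Mukaiyama–Michael additions and aldehyde allylations. The two new centres (C3a, C4) are uncontrolled and are erased in step 3.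

**Step 3**
Reactants: 7 (3R)-2-(1-hydroxy-3-methylbut-3-en-1-yl)-3-methyl-3-(prop-2-en-1-yl)cyclopentan-1-one
Product: 10 (8aR)-6,8a-dimethyl-1,2,8,8a-tetrahydroazulen-3(5H)-one, via hydroxy ketone 8 (not isolated), via mesylate 9 (not isolated)
Conditions: second-generation Grubbs catalyst (H2IMes)(PCy3)Cl2Ru=CHPh (5 mol%), CH2Cl2 (5 mM), 40 °C; then Et3N, MsCl, 0 °C → rt
Reagents that add atoms: none
Why: Ring-closing metathesis of the allyl and methallyl termini closes ring B with the C6=C7 alkene, and E1cB elimination of the β-mesyloxy ketone then converges all diastereomers of 7 on one enone (Et3N only and short contact, to avoid drift of the skipped diene into conjugation).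

**Step 4**
Reactants: 10 (8aR)-6,8a-dimethyl-1,2,8,8a-tetrahydroazulen-3(5H)-one
Product: 11 (3R,8aR)-6,8a-dimethyl-3-(propan-2-yl)-1,2,3,5,8,8a-hexahydroazulen-3-ol
Conditions: iPrMgCl, anhydrous CeCl3, THF, −78 → −20 °C; aq NH4Cl
Reagents that add atoms: isopropylmagnesium chloride CC(C)[Mg]Cl
Why: The organocerium reagent adds 1,2 to the enone (Imamoto conditions suppress enolisation, reduction and 1,4-addition) from the face opposite the pseudo-axial C8a methyl, which sets C3 with the hydroxyl cis to that methyl.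

**Step 5**
Reactants: 11 (3R,8aR)-6,8a-dimethyl-3-(propan-2-yl)-1,2,3,5,8,8a-hexahydroazulen-3-ol
Product: 12 (3R,3aS,4R,8aR)-3a,4-epoxy-6,8a-dimethyl-3-(propan-2-yl)-1,2,3,3a,4,5,8,8a-octahydroazulen-3-ol
Conditions: VO(acac)2 (5 mol%), t-BuOOH (1.5 equiv, decane), 2,6-lutidine (10 mol%), toluene, 0 °C → rt
Reagents that add atoms: tert-butyl hydroperoxide CC(C)(C)OO
Why: Hydroxyl-directed epoxidation through a pentavalent vanadium alkoxide/alkylperoxide touches only the allylic C3a=C4 alkene (C6=C7 is left alone) and delivers oxygen on the face of the C3 hydroxyl, so the C4–O bond is formed with C4 as R.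

**Step 6**
Reactants: 12 (3R,3aS,4R,8aR)-3a,4-epoxy-6,8a-dimethyl-3-(propan-2-yl)-1,2,3,3a,4,5,8,8a-octahydroazulen-3-ol
Product: 13 (3R,3aS,4R,8aR)-6,8a-dimethyl-3-(propan-2-yl)-1,2,3,3a,4,5,8,8a-octahydroazulene-3,4-diol
Conditions: Cp2TiCl2 (30 mol%), Zn dust, 2,4,6-collidine hydrochloride, 1,4-cyclohexadiene, THF, rt
Reagents that add atoms: none
Why: Cp2TiCl (trivalent titanium) opens the epoxide at the more substituted C3a–O bond (Nugent–RajanBabu/Gansäuer reductive epoxide opening), and the tertiary C3a radical takes hydrogen from 1,4-cyclohexadiene on the face opposite the titanium alkoxide, the C3 hydroxyl and the C8a methyl, which sets C3a as S (trans ring fusion) and leaves C4–O untouched.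

**Step 7**
Reactants: 13 (3R,3aS,4R,8aR)-6,8a-dimethyl-3-(propan-2-yl)-1,2,3,3a,4,5,8,8a-octahydroazulene-3,4-diol; 14 4-(acetyloxy)benzoyl chloride
Product: 16 (3R,3aS,4R,8aR)-3-hydroxy-6,8a-dimethyl-3-(propan-2-yl)-1,2,3,3a,4,5,8,8a-octahydroazulen-4-yl 4-hydroxybenzoate, via acetate 15 (not isolated)
Conditions: 14 (2 equiv), Et3N, DMAP (1 equiv), CH2Cl2, 0 → 40 °C; then pyrrolidine, rt
Reagents that add atoms: none
Why: DMAP-catalysed acylation takes place only at the secondary C4 hydroxyl (the tertiary C3 hydroxyl is inert) with retention at C4, and pyrrolidine then cleaves the activated aryl acetate by aminolysis far faster than the hindered alkyl benzoate.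

## Compound list

1 | 3-methylbut-3-en-1-ol | CC(=C)CCO | starting material
2 | 3-methylbut-3-enal | CC(=C)CC=O | intermediate
3 | 3-methylcyclopent-2-en-1-one | CC1=CC(=O)CC1 | starting material
4 | trimethyl(prop-2-en-1-yl)silane (allyltrimethylsilane) | C=CC[Si](C)(C)C | starting material
5 | trimethyl{[(3R)-3-methyl-3-(prop-2-en-1-yl)cyclopent-1-en-1-yl]oxy}silane | C=CC[C@@]1(C)CCC(O[Si](C)(C)C)=C1 | intermediate
6 | (3R)-3-methyl-2-{3-methyl-1-[(trimethylsilyl)oxy]but-3-en-1-yl}-3-(prop-2-en-1-yl)cyclopentan-1-one, diastereomer mixture at C2 and C1′ | C=CC[C@@]1(C)CCC(=O)C1C(O[Si](C)(C)C)CC(C)=C | intermediate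
7 | (3R)-2-(1-hydroxy-3-methylbut-3-en-1-yl)-3-methyl-3-(prop-2-en-1-yl)cyclopentan-1-one, diastereomer mixture at C2 and C1′ | C=CC[C@@]1(C)CCC(=O)C1C(O)CC(C)=C | intermediate
8 | (8aR)-4-hydroxy-6,8a-dimethyl-1,2,3a,4,8,8a-hexahydroazulen-3(5H)-one, diastereomer mixture at C3a and C4 | CC1=CC[C@@]2(C)CCC(=O)C2C(O)C1 | intermediate
9 | (8aR)-6,8a-dimethyl-3-oxo-1,2,3,3a,4,5,8,8a-octahydroazulen-4-yl methanesulfonate, diastereomer mixture at C3a and C4 | CC1=CC[C@@]2(C)CCC(=O)C2C(OS(C)(=O)=O)C1 | intermediate
10 | (8aR)-6,8a-dimethyl-1,2,8,8a-tetrahydroazulen-3(5H)-one | CC1=CC[C@@]2(C)CCC(=O)C2=CC1 | intermediate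
11 | (3R,8aR)-6,8a-dimethyl-3-(propan-2-yl)-1,2,3,5,8,8a-hexahydroazulen-3-ol | CC1=CC[C@@]2(C)CC[C@@](O)(C(C)C)C2=CC1 | intermediate
12 | (3R,3aS,4R,8aR)-3a,4-epoxy-6,8a-dimethyl-3-(propan-2-yl)-1,2,3,3a,4,5,8,8a-octahydroazulen-3-ol | CC1=CC[C@@]2(C)CC[C@@](O)(C(C)C)[C@]23O[C@@H]3C1 | intermediate
13 | (3R,3aS,4R,8aR)-6,8a-dimethyl-3-(propan-2-yl)-1,2,3,3a,4,5,8,8a-octahydroazulene-3,4-diol | CC1=CC[C@@]2(C)CC[C@@](O)(C(C)C)[C@@H]2[C@H](O)C1 | intermediate
14 | 4-(acetyloxy)benzoyl chloride | CC(=O)Oc1ccc(cc1)C(Cl)=O | starting material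
15 | (3R,3aS,4R,8aR)-3-hydroxy-6,8a-dimethyl-3-(propan-2-yl)-1,2,3,3a,4,5,8,8a-octahydroazulen-4-yl 4-(acetyloxy)benzoate | CC1=CC[C@@]2(C)CC[C@@](O)(C(C)C)[C@@H]2[C@H](OC(=O)c2ccc(OC(C)=O)cc2)C1 | intermediate
16 | (3R,3aS,4R,8aR)-3-hydroxy-6,8a-dimethyl-3-(propan-2-yl)-1,2,3,3a,4,5,8,8a-octahydroazulen-4-yl 4-hydroxybenzoate | CC1=CC[C@@]2(C)CC[C@@](O)(C(C)C)[C@@H]2[C@H](OC(=O)c2ccc(O)cc2)C1 | target

## Step count and risks

Total step count: 7. Longest linear sequence: 7 steps (1 → 2 → 7 → 10 → 11 → 12 → 13 → 16, steps 1–7). The route is fully linear: aldehyde 2 from step 1 is a reactant in step 2, and 3, 4 and 14 enter as purchased materials.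

**Step 2 (the new reaction).** The enantioselectivity at C8a, or the one-pot aldol at the hindered enol silane carbon, may fall short. The fallback uses known chemistry, sets out from aldehyde 2 and returns at 7, with 3 and 4 replaced. Commercial 3-ethoxycyclopent-2-en-1-one (CCOC1=CC(=O)CC1) is treated with allylmagnesium bromide (CH2=CHCH2MgBr) and then dilute HCl (Stork–Danheiser addition–transposition) to give 3-(prop-2-en-1-yl)cyclopent-2-en-1-one F1. Copper-catalysed asymmetric conjugate addition of Me3Al (Cu(OTf)2 with a chiral sulfonate-bearing N-heterocyclic carbene ligand made from its imidazolinium salt) now brings in the methyl group and gives the dimethylaluminium (R)-enolate F2. The ligand enantiomer is chosen for the R centre. F2 is intercepted in the same flask with 2 to give 7 after aqueous work-up.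

**Step 4.** Isopropyl transfer to the hindered, enolisable enone may stall or give reduction, and the facial ratio is unproven. The fallback sets out from 10 and returns at 11. Isopropenylmagnesium bromide (CH2=C(CH3)MgBr) with CeCl3 (an sp2 nucleophile that is smaller and has no β-hydride to deliver) gives the (3R,8aR)-isopropenyl carbinol F3. Hydrogenation with RhCl(PPh3)3 under H2 (1 atm, benzene) then reduces only the 1,1-disubstituted alkene and leaves both trisubstituted alkenes, giving 11.

**Step 6.** The hydrogen transfer to the C3a radical may not be face-selective, or the hindered epoxide may deoxygenate back to 11. The fallback sets out from 11 (so 12 is not needed) and returns at 13. Chlorodimethylsilane/imidazole gives the dimethylsilyl ether F4. Thiol-catalysed radical-chain intramolecular hydrosilylation (tert-dodecanethiol, radical initiator, 65 °C) closes the oxasilolane F5: the silyl radical attacks C4 5-endo from the oxygen-bearing face, and the thiol transfers hydrogen to C3a on the face left open by the silicon bridge. Tamao–Fleming oxidation (H2O2, KF, KHCO3, THF/MeOH) turns C4–Si into C4–OH with retention and frees the C3 hydroxyl, giving 13.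

## Further compounds

F1 | step 2 | 3-(prop-2-en-1-yl)cyclopent-2-en-1-one | C=CCC1=CC(=O)CC1
F2 | step 2 | dimethylaluminium enolate of (3R)-3-methyl-3-(prop-2-en-1-yl)cyclopentan-1-one (C1=C2 enolate) | C=CC[C@@]1(C)CCC(O[Al](C)C)=C1
F3 | step 4 | (3R,8aR)-6,8a-dimethyl-3-(prop-1-en-2-yl)-1,2,3,5,8,8a-hexahydroazulen-3-ol | CC1=CC[C@@]2(C)CC[C@@](O)(C(C)=C)C2=CC1
F4 | step 6 | dimethylsilyl ether of 11, [(3R,8aR)-6,8a-dimethyl-3-(propan-2-yl)-1,2,3,5,8,8a-hexahydroazulen-3-yl]oxy(dimethyl)silane | CC1=CC[C@@]2(C)CC[C@@](O[SiH](C)C)(C(C)C)C2=CC1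
F5 | step 6 | cyclic dimethylsilylene bridging O3 and C4 of the trans-fused skeleton (2,2-dimethyl-1-oxa-2-silacyclopentane fused at C3/C3a/C4, configuration as in 13) | CC1=CC[C@@]2(C)CC[C@]3(C(C)C)O[Si](C)(C)[C@H](C1)[C@H]23
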